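**Retrosynthetic overview**

1. Locants (pentalene numbering): ring A = C3a–C4(styryl)–C5–C6(=O)–C6a(OH); ring B = C1(=O)–C2(aryl)–C3(aryl)–C3a–C6a. The target arises by sevenfold O-demethylation of its heptamethyl ether, whose C4=C5 bond comes from Saegusa–Ito dehydrogenation of a 2-hydroxycyclopentanone.
2. Key disconnection: ring A is cut at C4–C5 and C6–C6a into acetaldehyde (C5, C6) and a ring-B 5-alkylidenecyclopent-3-ene-1,2-dione (C4, C3a, C6a); both bonds form in one flask by a dual amine/carbene Michael–crossed-benzoin (3+2) cascade.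
3. Enabling feature: ring A carries its C6 ketone next to the tertiary C6a carbinol (an α-ketol, the retron of a benzoin addition), and C4 stands 1,3 to C6a. With C6a as one ketone of a 1,2-dione in ring B and C3a=C4 as its alkylidene, C4 and C6a are a 1,3-bis-electrophile that acetaldehyde answers as C5 enamine nucleophile and C6 acyl anion.
4. The alkylidene dione comes from Knoevenagel condensation of the diaryl 1,2-dione with (E)-3,5-dimethoxycinnamaldehyde (Wittig product). The dione comes from α′-hydroxylation and oxidation of the 2,3-diarylcyclopentenone, built on 3-ethoxycyclopent-2-enone by bromination, Suzuki–Miyaura coupling and Stork–Danheiser aryl addition.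
5. Order of rings: ring B is bought as the five-membered enone and dressed first; ring A is formed last, in the key step.

Key step: step 8

Assumption: the alkylidene geometry of the Knoevenagel product and the C-4 configuration of the key-step product are immaterial, because both carbons are rehybridised later; the carbene named in step 8 and the prolinol ether enantiomer chosen to deliver the drawn configuration are taken to be the matched pair leading to (6aS), and the mirror-image carbene precatalyst is used if the sense of induction proves opposite.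

**Route**

Step 1
Reactants: 1 3-ethoxycyclopent-2-en-1-one
Product: 2 2-bromo-3-ethoxycyclopent-2-en-1-one
Conditions: NBS, CH2Cl2, 0 °C to 23 °C
Reagents that add atoms: N-bromosuccinimide, O=C1CCC(=O)N1Br
Why: Electrophilic bromination at the nucleophilic α-carbon of the vinylogous ester gives the 2-bromo enone, the handle for the first aryl group.

Step 2
Reactants: 2 2-bromo-3-ethoxycyclopent-2-en-1-one; 3 (3,4,5-trimethoxyphenyl)boronic acid
Product: 4 3-ethoxy-2-(3,4,5-trimethoxyphenyl)cyclopent-2-en-1-one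
Conditions: Pd(PPh3)4 (5 mol%), K2CO3, 1,4-dioxane/H2O, 90 °C
Reagents that add atoms: none
Why: Suzuki–Miyaura coupling of the activated alkenyl bromide with the electron-rich arylboronic acid places the future C-2 aryl group.

Step 3
Reactants: 4 3-ethoxy-2-(3,4,5-trimethoxyphenyl)cyclopent-2-en-1-one; 5 (3,5-dimethoxyphenyl)magnesium chloride
Product: 7 3-(3,5-dimethoxyphenyl)-2-(3,4,5-trimethoxyphenyl)cyclopent-2-en-1-one, via tertiary allylic alcohol 6 (not isolated)
Conditions: THF, 0 °C to 23 °C; then 1 M HCl, 23 °C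
Reagents that add atoms: water, O
Why: Stork–Danheiser sequence, in which 1,2-addition of the aryl Grignard reagent to the vinylogous ester carbonyl and acid hydrolysis of the enol ether (loss of ethanol and water) transpose the enone so that the new aryl group ends at C-3.

Step 4
Reactants: 7 3-(3,5-dimethoxyphenyl)-2-(3,4,5-trimethoxyphenyl)cyclopent-2-en-1-one
Product: 9 rac-3-(3,5-dimethoxyphenyl)-5-hydroxy-2-(3,4,5-trimethoxyphenyl)cyclopent-2-en-1-one, via potassium dienolate 8 (not isolated)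
Conditions: KN(SiMe3)2, THF, −78 °C; then 2-(phenylsulfonyl)-3-phenyloxaziridine, −78 °C; AcOH quench
Reagents that add atoms: 2-(phenylsulfonyl)-3-phenyloxaziridine, O=S(=O)(c1ccccc1)N1OC1c1ccccc1
Why: Kinetic deprotonation at C-5 (α′) gives the cross-conjugated enolate, which the N-sulfonyloxaziridine hydroxylates (enolate oxidation); the new stereocentre is racemic and is destroyed in step 5.

Step 5
Reactants: 9 rac-3-(3,5-dimethoxyphenyl)-5-hydroxy-2-(3,4,5-trimethoxyphenyl)cyclopent-2-en-1-one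
Product: 10 4-(3,5-dimethoxyphenyl)-3-(3,4,5-trimethoxyphenyl)cyclopent-3-ene-1,2-dione
Conditions: Dess–Martin periodinane, CH2Cl2, 0 °C to 23 °C
Reagents that add atoms: none
Why: Dess–Martin oxidation of the α-ketol gives the 1,2-dione, which should stay in the diketo form because its enol would be a cyclopentadienone; it is used at once.

Step 6
Reactants: 11 3,5-dimethoxybenzaldehyde; 12 (triphenylphosphoranylidene)acetaldehyde
Product: 13 (2E)-3-(3,5-dimethoxyphenyl)prop-2-enal
Conditions: toluene, 80 °C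
Reagents that add atoms: none
Why: Wittig olefination with the stabilised formyl ylide should give the (E)-enal.

Step 7
Reactants: 10 4-(3,5-dimethoxyphenyl)-3-(3,4,5-trimethoxyphenyl)cyclopent-3-ene-1,2-dione; 13 (2E)-3-(3,5-dimethoxyphenyl)prop-2-enal
Product: 14 (5Z)-4-(3,5-dimethoxyphenyl)-5-[(2E)-3-(3,5-dimethoxyphenyl)prop-2-en-1-ylidene]-3-(3,4,5-trimethoxyphenyl)cyclopent-3-ene-1,2-dione
Conditions: piperidine (10 mol%), AcOH (10 mol%), toluene, 4 Å molecular sieves, 40 °C
Reagents that add atoms: none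
Why: Knoevenagel condensation, in which the C-5 methylene (acidified by the dione and, vinylogously, by the enone) condenses with the enal carbonyl and loss of water makes the 1,2-mode irreversible; the alkylidene isomer drawn is the one expected on steric grounds.

Step 8
Reactants: 14 (5Z)-4-(3,5-dimethoxyphenyl)-5-[(2E)-3-(3,5-dimethoxyphenyl)prop-2-en-1-ylidene]-3-(3,4,5-trimethoxyphenyl)cyclopent-3-ene-1,2-dione; 15 acetaldehyde
Product: 17 (3aS,4R,6aS)-3-(3,5-dimethoxyphenyl)-4-[(E)-2-(3,5-dimethoxyphenyl)ethenyl]-6a-hydroxy-2-(3,4,5-trimethoxyphenyl)-3a,4,5,6a-tetrahydropentalene-1,6-dione, via keto aldehyde 16 (not isolated)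
Conditions: acetaldehyde (5 equiv), α,α-diphenylprolinol trimethylsilyl ether (20 mol%, enantiomer giving (3R)-16), (5aS,10bR)-2-(pentafluorophenyl)-5a,10b-dihydro-4H,6H-indeno[2,1-b][1,2,4]triazolo[4,3-d][1,4]oxazinium tetrafluoroborate (10 mol%), NaOAc (20 mol%), CHCl3, 4 °C to 23 °C
Reagents that add atoms: none
Why: The prolinol ether turns acetaldehyde into its enamine, which adds to C-4, the β-carbon of the exocyclic enone activated by both ring carbonyls, to give keto aldehyde 16 (C4–C5 bond); the triazolylidene carbene then converts the aldehyde into a Breslow acyl-anion equivalent that attacks the neighbouring C-6a ketone (C6–C6a bond, intramolecular crossed benzoin reaction), so ring A with its tertiary α-ketol arises in one flask. The closest known reaction type is the dual secondary-amine/N-heterocyclic-carbene Michael–crossed-benzoin cascade of enolisable aldehydes with alkylidene 1,3-dicarbonyl compounds, which builds 2-hydroxycyclopentanones in the same manner. Ring A closes in the 5-exo-trig mode (acyl-anion carbon C-6 onto the C-6a carbonyl). C-4 is set by the prolinol ether (enamine attack from its unshielded face in an acyclic synclinal transition state), C-3a is epimerisable next to the dione and ends cis to the new hydroxyl because only the cis-fused bicyclo[3.3.0]octane can close, and C-6a is set by the chiral carbene, reinforced by the preference of the C-4 styryl group for the convex face. The step needs 1,4- and not 1,6-addition of the enamine, and acyl-anion addition to C-6a and not to C-1 or (Stetter mode) to C-3: C-4 is the more accessible and more activated terminus, only the C-6a ketone gives a fused five-membered ring and it is activated by the vicinal C-1 carbonyl, and C-3 is fully substituted.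

Step 9
Reactants: 17 (3aS,4R,6aS)-3-(3,5-dimethoxyphenyl)-4-[(E)-2-(3,5-dimethoxyphenyl)ethenyl]-6a-hydroxy-2-(3,4,5-trimethoxyphenyl)-3a,4,5,6a-tetrahydropentalene-1,6-dione
Product: 20 (3aS,6aS)-3-(3,5-dimethoxyphenyl)-4-[(E)-2-(3,5-dimethoxyphenyl)ethenyl]-6a-hydroxy-2-(3,4,5-trimethoxyphenyl)-3a,6a-dihydropentalene-1,6-dione, via bis-silyl dienol ether 18 (not isolated), via silyl-protected enone 19 (not isolated)
Conditions: TMSOTf, Et3N, CH2Cl2, −78 °C to 0 °C; then Pd(OAc)2 (1.1 equiv), MeCN, 23 °C; then 1 M HCl, THF, 0 °C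
Reagents that add atoms: none
Why: Saegusa–Ito oxidation, in which the C-6 ketone can enolise only towards C-5 (C-6a is quaternary), so one silyl enol ether forms (the tertiary hydroxyl is silylated as well) and its palladium enolate loses the allylic C-4 hydrogen by β-hydride elimination; C-3a and C-6a are untouched and the acidic work-up frees the tertiary alcohol.

Step 10
Reactants: 20 (3aS,6aS)-3-(3,5-dimethoxyphenyl)-4-[(E)-2-(3,5-dimethoxyphenyl)ethenyl]-6a-hydroxy-2-(3,4,5-trimethoxyphenyl)-3a,6a-dihydropentalene-1,6-dione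
Product: 21 (3aS,6aS)-3-(3,5-dihydroxyphenyl)-4-[(E)-2-(3,5-dihydroxyphenyl)ethenyl]-6a-hydroxy-2-(3,4,5-trihydroxyphenyl)-3a,6a-dihydropentalene-1,6-dione (CNP0306657.1)
Conditions: BBr3 (15 equiv), CH2Cl2, −78 °C to 0 °C; then MeOH, H2O
Reagents that add atoms: none
Why: Boron tribromide cleaves the seven aryl methyl ethers at the methyl carbon and should leave the tertiary α-ketol (its cation would be destabilised by two carbonyl groups) and the cis ring fusion untouched.

**Compound list**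

1 | 3-ethoxycyclopent-2-en-1-one | CCOC1=CC(=O)CC1 | starting material
2 | 2-bromo-3-ethoxycyclopent-2-en-1-one | CCOC1=C(Br)C(=O)CC1 | intermediate
3 | (3,4,5-trimethoxyphenyl)boronic acid | COc1cc(B(O)O)cc(OC)c1OC | starting material
4 | 3-ethoxy-2-(3,4,5-trimethoxyphenyl)cyclopent-2-en-1-one | CCOC1=C(c2cc(OC)c(OC)c(OC)c2)C(=O)CC1 | intermediate
5 | (3,5-dimethoxyphenyl)magnesium chloride | COc1cc([Mg]Cl)cc(OC)c1 | starting material
6 | rac-1-(3,5-dimethoxyphenyl)-3-ethoxy-2-(3,4,5-trimethoxyphenyl)cyclopent-2-en-1-ol (formed as its chloromagnesium alkoxide) | CCOC1=C(c2cc(OC)c(OC)c(OC)c2)C(O)(c2cc(OC)cc(OC)c2)CC1 | intermediate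
7 | 3-(3,5-dimethoxyphenyl)-2-(3,4,5-trimethoxyphenyl)cyclopent-2-en-1-one | O=C1CCC(c2cc(OC)cc(OC)c2)=C1c1cc(OC)c(OC)c(OC)c1 | intermediate
8 | potassium 4-(3,5-dimethoxyphenyl)-5-(3,4,5-trimethoxyphenyl)cyclopenta-1,4-dien-1-olate | [K+].[O-]C1=CCC(c2cc(OC)cc(OC)c2)=C1c1cc(OC)c(OC)c(OC)c1 | intermediate
9 | rac-3-(3,5-dimethoxyphenyl)-5-hydroxy-2-(3,4,5-trimethoxyphenyl)cyclopent-2-en-1-one | O=C1C(O)CC(c2cc(OC)cc(OC)c2)=C1c1cc(OC)c(OC)c(OC)c1 | intermediate
10 | 4-(3,5-dimethoxyphenyl)-3-(3,4,5-trimethoxyphenyl)cyclopent-3-ene-1,2-dione | O=C1C(=O)CC(c2cc(OC)cc(OC)c2)=C1c1cc(OC)c(OC)c(OC)c1 | intermediate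
11 | 3,5-dimethoxybenzaldehyde | COc1cc(C=O)cc(OC)c1 | starting material
12 | (triphenylphosphoranylidene)acetaldehyde | O=CC=P(c1ccccc1)(c1ccccc1)c1ccccc1 | starting material
13 | (2E)-3-(3,5-dimethoxyphenyl)prop-2-enal | O=C/C=C/c1cc(OC)cc(OC)c1 | intermediate
14 | (5Z)-4-(3,5-dimethoxyphenyl)-5-[(2E)-3-(3,5-dimethoxyphenyl)prop-2-en-1-ylidene]-3-(3,4,5-trimethoxyphenyl)cyclopent-3-ene-1,2-dione | O=C1C(=O)/C(=C\C=C\c2cc(OC)cc(OC)c2)C(c2cc(OC)cc(OC)c2)=C1c1cc(OC)c(OC)c(OC)c1 | intermediate
15 | acetaldehyde | CC=O | starting material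
16 | (3R,4E)-5-(3,5-dimethoxyphenyl)-3-[2-(3,5-dimethoxyphenyl)-4,5-dioxo-3-(3,4,5-trimethoxyphenyl)cyclopent-2-en-1-yl]pent-4-enal (epimers at the ring carbon, interconverting) | O=CC[C@H](/C=C/c1cc(OC)cc(OC)c1)C1C(c2cc(OC)cc(OC)c2)=C(c2cc(OC)c(OC)c(OC)c2)C(=O)C1=O | intermediate
17 | (3aS,4R,6aS)-3-(3,5-dimethoxyphenyl)-4-[(E)-2-(3,5-dimethoxyphenyl)ethenyl]-6a-hydroxy-2-(3,4,5-trimethoxyphenyl)-3a,4,5,6a-tetrahydropentalene-1,6-dione (cis-fused, styryl on the convex face) | O=C1C[C@H](/C=C/c2cc(OC)cc(OC)c2)[C@H]2C(c3cc(OC)cc(OC)c3)=C(c3cc(OC)c(OC)c(OC)c3)C(=O)[C@@]12O | intermediate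
18 | bis(trimethylsilyl) derivative of 17: C-6 trimethylsilyl enol ether (C5=C6) and C-6a trimethylsilyl ether, configuration as in 17 | C[Si](C)(C)OC1=C[C@H](/C=C/c2cc(OC)cc(OC)c2)[C@H]2C(c3cc(OC)cc(OC)c3)=C(c3cc(OC)c(OC)c(OC)c3)C(=O)[C@@]12O[Si](C)(C)C | intermediate
19 | (3aS,6aS)-3-(3,5-dimethoxyphenyl)-4-[(E)-2-(3,5-dimethoxyphenyl)ethenyl]-2-(3,4,5-trimethoxyphenyl)-6a-(trimethylsilyloxy)-3a,6a-dihydropentalene-1,6-dione | O=C1C=C(/C=C/c2cc(OC)cc(OC)c2)[C@H]2C(c3cc(OC)cc(OC)c3)=C(c3cc(OC)c(OC)c(OC)c3)C(=O)[C@@]12O[Si](C)(C)C | intermediate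
20 | (3aS,6aS)-3-(3,5-dimethoxyphenyl)-4-[(E)-2-(3,5-dimethoxyphenyl)ethenyl]-6a-hydroxy-2-(3,4,5-trimethoxyphenyl)-3a,6a-dihydropentalene-1,6-dione | O=C1C=C(/C=C/c2cc(OC)cc(OC)c2)[C@H]2C(c3cc(OC)cc(OC)c3)=C(c3cc(OC)c(OC)c(OC)c3)C(=O)[C@@]12O | intermediate
21 | (3aS,6aS)-3-(3,5-dihydroxyphenyl)-4-[(E)-2-(3,5-dihydroxyphenyl)ethenyl]-6a-hydroxy-2-(3,4,5-trihydroxyphenyl)-3a,6a-dihydropentalene-1,6-dione (CNP0306657.1) | O=C1C=C(/C=C/c2cc(O)cc(O)c2)[C@H]2C(c3cc(O)cc(O)c3)=C(c3cc(O)c(O)c(O)c3)C(=O)[C@@]12O | target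

**Step count and risks**

Total step count: 10. Longest linear sequence: 9 steps (steps 1–5 and 7–10, from 1 to 21); step 6 is a one-step side branch.

Steps most likely to fail:

1. Step 8. Self-aldol or self-benzoin reaction of acetaldehyde, or an intermolecular Stetter addition of acetaldehyde to C-4, may outrun the enamine Michael addition, and the benzoin closure may show poor facial selectivity. The fallback closes ring A by the complementary (3+2) mode, which also arrives directly at the enone oxidation level; it sets out from 13 and 10 and comes back at 20. Enal 13 is homologated (CBr4, PPh3) to 1-[(1E)-4,4-dibromobuta-1,3-dien-1-yl]-3,5-dimethoxybenzene F1. n-BuLi converts this into lithium (3E)-4-(3,5-dimethoxyphenyl)but-3-en-1-yn-1-ide F2, which is formylated with DMF to (4E)-5-(3,5-dimethoxyphenyl)pent-4-en-2-ynal F3. Pyrrolidine-mediated Michael addition of dione 10 (through C-5) to F3 gives (2Z,4E)-5-(3,5-dimethoxyphenyl)-3-[2-(3,5-dimethoxyphenyl)-4,5-dioxo-3-(3,4,5-trimethoxyphenyl)cyclopent-2-en-1-yl]penta-2,4-dienal F4. The triazolium carbene of step 8 then closes ring A by crossed benzoin addition to give 20.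

2. Step 10. Exhaustive ether cleavage may be accompanied by acid-mediated addition of bromide or of the liberated phenols to the ring-A dienone, or may stop short of completion. The fallback moves the ether cleavage in front of the dehydrogenation and changes the phenol protection; it sets out from 17 and comes back at 21. BBr3 converts 17 into (3aS,4R,6aS)-3-(3,5-dihydroxyphenyl)-4-[(E)-2-(3,5-dihydroxyphenyl)ethenyl]-6a-hydroxy-2-(3,4,5-trihydroxyphenyl)-3a,4,5,6a-tetrahydropentalene-1,6-dione F5. Ac2O/pyridine gives its heptaacetate F6. 2-Iodoxybenzoic acid in DMSO at 65 °C dehydrogenates C4–C5 to the heptaacetate of the target F7, and HCl in MeOH at 23 °C removes the acetates to give 21.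

3. Step 7. Self-condensation of the enolisable dione, conjugate addition to the enal, or addition of a second dione to the product may erode the condensation. The fallback replaces the equilibrating amine catalysis by a directed aldol addition and a separate elimination; it sets out from 10 and 13 and comes back at 14. LiN(SiMe3)2 at −78 °C converts 10 into lithium 3-(3,5-dimethoxyphenyl)-5-oxo-4-(3,4,5-trimethoxyphenyl)cyclopenta-1,3-dien-1-olate F8. This adds to the carbonyl group of 13 under kinetic control to give 4-(3,5-dimethoxyphenyl)-5-[(2E)-3-(3,5-dimethoxyphenyl)-1-hydroxyprop-2-en-1-yl]-3-(3,4,5-trimethoxyphenyl)cyclopent-3-ene-1,2-dione F9. MsCl/Et3N gives the corresponding methanesulfonate F10, from which DBU eliminates to 14.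

Further compounds
F1 | step 8 | 1-[(1E)-4,4-dibromobuta-1,3-dien-1-yl]-3,5-dimethoxybenzene | BrC(Br)=C/C=C/c1cc(OC)cc(OC)c1
F2 | step 8 | lithium (3E)-4-(3,5-dimethoxyphenyl)but-3-en-1-yn-1-ide | [Li]C#C/C=C/c1cc(OC)cc(OC)c1
F3 | step 8 | (4E)-5-(3,5-dimethoxyphenyl)pent-4-en-2-ynal | O=CC#C/C=C/c1cc(OC)cc(OC)c1
F4 | step 8 | (2Z,4E)-5-(3,5-dimethoxyphenyl)-3-[2-(3,5-dimethoxyphenyl)-4,5-dioxo-3-(3,4,5-trimethoxyphenyl)cyclopent-2-en-1-yl]penta-2,4-dienal | O=C/C=C(/C=C/c1cc(OC)cc(OC)c1)C1C(c2cc(OC)cc(OC)c2)=C(c2cc(OC)c(OC)c(OC)c2)C(=O)C1=O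
F5 | step 10 | (3aS,4R,6aS)-3-(3,5-dihydroxyphenyl)-4-[(E)-2-(3,5-dihydroxyphenyl)ethenyl]-6a-hydroxy-2-(3,4,5-trihydroxyphenyl)-3a,4,5,6a-tetrahydropentalene-1,6-dione | O=C1C[C@H](/C=C/c2cc(O)cc(O)c2)[C@H]2C(c3cc(O)cc(O)c3)=C(c3cc(O)c(O)c(O)c3)C(=O)[C@@]12O
F6 | step 10 | heptaacetate (all seven phenols) of F5 | O=C1C[C@H](/C=C/c2cc(OC(C)=O)cc(OC(C)=O)c2)[C@H]2C(c3cc(OC(C)=O)cc(OC(C)=O)c3)=C(c3cc(OC(C)=O)c(OC(C)=O)c(OC(C)=O)c3)C(=O)[C@@]12O
F7 | step 10 | heptaacetate (all seven phenols) of 21 | O=C1C=C(/C=C/c2cc(OC(C)=O)cc(OC(C)=O)c2)[C@H]2C(c3cc(OC(C)=O)cc(OC(C)=O)c3)=C(c3cc(OC(C)=O)c(OC(C)=O)c(OC(C)=O)c3)C(=O)[C@@]12O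
F8 | step 7 | lithium 3-(3,5-dimethoxyphenyl)-5-oxo-4-(3,4,5-trimethoxyphenyl)cyclopenta-1,3-dien-1-olate | [Li+].[O-]C1=CC(c2cc(OC)cc(OC)c2)=C(c2cc(OC)c(OC)c(OC)c2)C1=O
F9 | step 7 | 4-(3,5-dimethoxyphenyl)-5-[(2E)-3-(3,5-dimethoxyphenyl)-1-hydroxyprop-2-en-1-yl]-3-(3,4,5-trimethoxyphenyl)cyclopent-3-ene-1,2-dione (mixture of diastereomers) | O=C1C(=O)C(C(O)/C=C/c2cc(OC)cc(OC)c2)C(c2cc(OC)cc(OC)c2)=C1c1cc(OC)c(OC)c(OC)c1
F10 | step 7 | methanesulfonate of F9 (mixture of diastereomers) | O=C1C(=O)C(C(OS(C)(=O)=O)/C=C/c2cc(OC)cc(OC)c2)C(c2cc(OC)cc(OC)c2)=C1c1cc(OC)c(OC)c(OC)c1
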